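**Retrosynthetic overview** (lactone ring numbered O1, C2(=O), C3, C4, C5; C7 is the carbinol carbon on C4)
1. Target 15 ⇐ 14 (fluoride removal of two aryl silyl ethers) ⇐ ketone 13 (CBS reduction sets C7) ⇐ dithiane 12 (mercury-assisted hydrolysis) ⇐ menthyl acetal 9 (saponification/NaBH4/relactonisation turns acetal carbon C5 into the lactone CH2).
2. 9 ⇐ dithiane 3 + furanone 6 + benzylic bromide 5 in one flask: 1,4-addition of the lithiated dithiane forms C4–C7, and benzylation of the resulting enolate forms the C3–CH2Ar bond, so two C–C bonds and both ring stereocentres arise together.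
3. Enabling feature: in the five-membered ring of 6 the C3=C4 double bond is conjugated with the C2 lactone carbonyl (C4 electrophilic, C3 becomes the enolate carbon) and sits next to the C5 acetal stereocentre, whose O-menthyl group blocks one face of the ring and is later erased.
4. Ring order: the lactone ring is bought with 6 and never built (it is opened and reclosed once, in step 6); both guaiacyl rings come from vanillin through the common silyl ether 2.

Key step: step 5

Assumption: furanone 6 is used as the single crystalline (5R) acetal diastereomer derived from (−)-menthol, a catalogue chiral building block; its C5 centre is the only source of the absolute configuration at C3 and C4.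

Step 1
Reactants: 1 vanillin
Product: 2 3-methoxy-4-(triisopropylsilyloxy)benzaldehyde
Conditions: TIPSCl, imidazole, DMF, rt
Reagents that add atoms: chlorotriisopropylsilane, CC(C)[Si](Cl)(C(C)C)C(C)C
Why: Imidazole-promoted O-silylation of the phenol should give a bulky aryl silyl ether that tolerates n-BuLi, hydride reagents and mercury salts and is removed at the end with buffered fluoride.

Step 2
Reactants: 2 3-methoxy-4-(triisopropylsilyloxy)benzaldehyde
Product: 3 2-[3-methoxy-4-(triisopropylsilyloxy)phenyl]-1,3-dithiane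
Conditions: HS(CH2)3SH, I2 (10 mol%), CH2Cl2, rt
Reagents that add atoms: propane-1,3-dithiol, SCCCS
Why: Iodine-catalysed dithioacetalisation of the aldehyde should give the 2-aryl-1,3-dithiane, an acyl anion equivalent (umpolung) whose C2–H is acidic enough for n-BuLi, under conditions mild enough to keep the silyl ether.

Step 3
Reactants: 2 3-methoxy-4-(triisopropylsilyloxy)benzaldehyde
Product: 4 [3-methoxy-4-(triisopropylsilyloxy)phenyl]methanol
Conditions: NaBH4, MeOH, 0 °C
Reagents that add atoms: none
Why: Borohydride reduction of the aromatic aldehyde should give the benzylic alcohol cleanly, the aryl silyl ether being inert to NaBH4 at this temperature.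

Step 4
Reactants: 4 [3-methoxy-4-(triisopropylsilyloxy)phenyl]methanol
Product: 5 [4-(bromomethyl)-2-methoxyphenoxy]triisopropylsilane
Conditions: CBr4, PPh3, CH2Cl2, 0 °C; short silica plug, used at once
Reagents that add atoms: tetrabromomethane, BrC(Br)(Br)Br
Why: The Appel reaction converts the primary benzylic alcohol into the bromide through an alkoxyphosphonium ion under neutral conditions, which should spare the silyl ether and the ionisation-prone electron-rich benzylic bromide.

Step 5
Reactants: 3 2-[3-methoxy-4-(triisopropylsilyloxy)phenyl]-1,3-dithiane; 6 (5R)-5-(l-menthyloxy)furan-2(5H)-one; 5 [4-(bromomethyl)-2-methoxyphenoxy]triisopropylsilane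
Product: 9 (3R,4R,5R)-3-{[3-methoxy-4-(triisopropylsilyloxy)phenyl]methyl}-4-{2-[3-methoxy-4-(triisopropylsilyloxy)phenyl]-1,3-dithian-2-yl}-5-(l-menthyloxy)oxolan-2-one, via 2-lithio-2-aryl-1,3-dithiane 7 (not isolated), via lithium enolate of the Michael adduct 8 (not isolated)
Conditions: n-BuLi, THF, −78 to −20 °C; then 6, −78 °C; then 5, DMPU, −78 °C to rt
Reagents that add atoms: none
Why: Deprotonation of 3 gives the soft, sulfur- and aryl-stabilised carbanion 7, which adds in a Michael sense to C4 of furanone 6 and thereby turns C3 into the carbon end of lithium enolate 8; 8 then displaces bromide from 5 (SN2 C-benzylation) to form the C3–CH2Ar bond, so that two C–C bonds, the whole carbon skeleton and both ring stereocentres arise in one flask from three simple pieces. The closest known reaction type is the tandem conjugate addition–enolate alkylation of 5-alkoxyfuran-2(5H)-ones with lithiated dithioacetals and benzylic halides. No ring is closed, since the lactone ring is already present in 6 and both new bonds are exocyclic to it. C4 is controlled by the C5 acetal centre, whose menthyloxy group shields one face of the flat ring so that 7 enters anti to it; C3 is then controlled by the new, very bulky dithianyl group on C4, the bromide approaching the enolate from the opposite face (3,4-trans and 4,5-trans). The step needs 1,4- instead of 1,2-addition, which the delocalised 2-aryl-dithianyl anion and the s-trans-locked cyclic enoate should secure, and C-alkylation without proton transfer, which the reactive benzylic bromide, the lithium counter-ion and DMPU as co-solvent favour.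

Step 6
Reactants: 9 (3R,4R,5R) menthyl acetal lactone from step 5
Product: 12 (3R,4R)-3-{[3-methoxy-4-(triisopropylsilyloxy)phenyl]methyl}-4-{2-[3-methoxy-4-(triisopropylsilyloxy)phenyl]-1,3-dithian-2-yl}oxolan-2-one, via ring-opened aldehyde carboxylate 10 (not isolated), via 4-hydroxy acid 11 (not isolated)
Conditions: NaBH4, KOH, EtOH/H2O, 0 °C to rt; then 1 M HCl to pH 2, rt
Reagents that add atoms: potassium hydroxide, [K+].[OH-]
Why: Saponification of the lactone carbonyl (which brings in one carboxylate oxygen from hydroxide) frees the C5 hemiacetal, which loses menthol to give aldehyde 10 that NaBH4 reduces in situ, and acidification relactonises hydroxy acid 11 (hydrolysis–reduction–lactonisation of a 5-alkoxy lactone), so that C5 should end as CH2 with the C2 carbonyl, the dithiane and the trans C3/C4 centres unchanged.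

Step 7
Reactants: 12 (3R,4R) dithianyl lactone
Product: 13 (3R,4R)-4-[3-methoxy-4-(triisopropylsilyloxy)benzoyl]-3-{[3-methoxy-4-(triisopropylsilyloxy)phenyl]methyl}oxolan-2-one
Conditions: HgCl2, CaCO3, MeCN/H2O (4:1), rt
Reagents that add atoms: water, O
Why: In this mercury-assisted dithioacetal hydrolysis, thiophilic divalent mercury opens the dithiane to a thionium ion (stabilised by the electron-rich aryl ring) that water converts into the aryl ketone, while CaCO3 keeps the medium near neutral so that the silyl ethers, the lactone and the now enolisable C4 centre (trans being the more stable arrangement) should survive.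

Step 8
Reactants: 13 (3R,4R) keto lactone
Product: 14 (3R,4R)-4-{(S)-hydroxy[3-methoxy-4-(triisopropylsilyloxy)phenyl]methyl}-3-{[3-methoxy-4-(triisopropylsilyloxy)phenyl]methyl}oxolan-2-one
Conditions: (R)-2-methyl-CBS-oxazaborolidine (20 mol%), BH3·SMe2, THF, −20 °C; MeOH quench
Reagents that add atoms: none
Why: In this Corey–Bakshi–Shibata reduction the (R)-oxazaborolidine should bind the ketone with the aryl group as the large substituent and deliver hydride to the face that gives the (S)-carbinol at C7, the acyclic 1,2-induction from C4 (hydride entering anti to ring carbon C3) being expected to point the same way, and borane at this temperature should leave the lactone untouched.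

Step 9
Reactants: 14 bis-silyl ether of the target
Product: 15 (3R,4R)-4-[(S)-hydroxy(4-hydroxy-3-methoxyphenyl)methyl]-3-[(4-hydroxy-3-methoxyphenyl)methyl]oxolan-2-one
Conditions: TBAF, AcOH, THF, 0 °C
Reagents that add atoms: none
Why: Fluoride-mediated desilylation (strong Si–F bond) should free both phenols, and buffering with acetic acid avoids the phenoxide that could open the lactone or expel the C7 hydroxyl through a quinone methide, so the three stereocentres are not touched.

**Compound list**
1 | vanillin (4-hydroxy-3-methoxybenzaldehyde) | COc1cc(C=O)ccc1O | starting material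
2 | 3-methoxy-4-(triisopropylsilyloxy)benzaldehyde | COc1cc(C=O)ccc1O[Si](C(C)C)(C(C)C)C(C)C | intermediate
3 | 2-[3-methoxy-4-(triisopropylsilyloxy)phenyl]-1,3-dithiane | COc1cc(C2SCCCS2)ccc1O[Si](C(C)C)(C(C)C)C(C)C | intermediate
4 | [3-methoxy-4-(triisopropylsilyloxy)phenyl]methanol | COc1cc(CO)ccc1O[Si](C(C)C)(C(C)C)C(C)C | intermediate
5 | [4-(bromomethyl)-2-methoxyphenoxy]triisopropylsilane | COc1cc(CBr)ccc1O[Si](C(C)C)(C(C)C)C(C)C | intermediate
6 | (5R)-5-{[(1R,2S,5R)-2-isopropyl-5-methylcyclohexyl]oxy}furan-2(5H)-one, i.e. (5R)-5-(l-menthyloxy)furan-2(5H)-one | CC(C)[C@@H]1CC[C@@H](C)C[C@H]1O[C@@H]1OC(=O)C=C1 | starting material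
7 | 2-lithio-2-[3-methoxy-4-(triisopropylsilyloxy)phenyl]-1,3-dithiane | [Li]C1(SCCCS1)c1ccc(O[Si](C(C)C)(C(C)C)C(C)C)c(OC)c1 | intermediate
8 | lithium enolate of the Michael adduct: (4R,5R)-4-(2-aryl-1,3-dithian-2-yl)-5-(l-menthyloxy)-4,5-dihydrofuran-2-olate, dithianyl trans to menthyloxy | [Li]OC1=C[C@@H](C2(SCCCS2)c2ccc(O[Si](C(C)C)(C(C)C)C(C)C)c(OC)c2)[C@H](O[C@@H]2C[C@H](C)CC[C@H]2C(C)C)O1 | intermediate
9 | (3R,4R,5R)-3-{[3-methoxy-4-(triisopropylsilyloxy)phenyl]methyl}-4-{2-[3-methoxy-4-(triisopropylsilyloxy)phenyl]-1,3-dithian-2-yl}-5-(l-menthyloxy)oxolan-2-one | O=C1[C@H](Cc2ccc(O[Si](C(C)C)(C(C)C)C(C)C)c(OC)c2)[C@@H](C2(SCCCS2)c2ccc(O[Si](C(C)C)(C(C)C)C(C)C)c(OC)c2)[C@H](O[C@@H]2C[C@H](C)CC[C@H]2C(C)C)O1 | intermediate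
10 | potassium (2R,3R)-2-{[3-methoxy-4-(triisopropylsilyloxy)phenyl]methyl}-3-{2-[3-methoxy-4-(triisopropylsilyloxy)phenyl]-1,3-dithian-2-yl}-4-oxobutanoate | [K+].[O-]C(=O)[C@H](Cc1ccc(O[Si](C(C)C)(C(C)C)C(C)C)c(OC)c1)[C@@H](C1(SCCCS1)c1ccc(O[Si](C(C)C)(C(C)C)C(C)C)c(OC)c1)C=O | intermediate
11 | (2R,3R)-4-hydroxy-2-{[3-methoxy-4-(triisopropylsilyloxy)phenyl]methyl}-3-{2-[3-methoxy-4-(triisopropylsilyloxy)phenyl]-1,3-dithian-2-yl}butanoic acid | OC(=O)[C@H](Cc1ccc(O[Si](C(C)C)(C(C)C)C(C)C)c(OC)c1)[C@@H](C1(SCCCS1)c1ccc(O[Si](C(C)C)(C(C)C)C(C)C)c(OC)c1)CO | intermediate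
12 | (3R,4R)-3-{[3-methoxy-4-(triisopropylsilyloxy)phenyl]methyl}-4-{2-[3-methoxy-4-(triisopropylsilyloxy)phenyl]-1,3-dithian-2-yl}oxolan-2-one | O=C1[C@H](Cc2ccc(O[Si](C(C)C)(C(C)C)C(C)C)c(OC)c2)[C@@H](C2(SCCCS2)c2ccc(O[Si](C(C)C)(C(C)C)C(C)C)c(OC)c2)CO1 | intermediate
13 | (3R,4R)-4-[3-methoxy-4-(triisopropylsilyloxy)benzoyl]-3-{[3-methoxy-4-(triisopropylsilyloxy)phenyl]methyl}oxolan-2-one | O=C1[C@H](Cc2ccc(O[Si](C(C)C)(C(C)C)C(C)C)c(OC)c2)[C@@H](C(=O)c2ccc(O[Si](C(C)C)(C(C)C)C(C)C)c(OC)c2)CO1 | intermediate
14 | (3R,4R)-4-{(S)-hydroxy[3-methoxy-4-(triisopropylsilyloxy)phenyl]methyl}-3-{[3-methoxy-4-(triisopropylsilyloxy)phenyl]methyl}oxolan-2-one | O=C1[C@H](Cc2ccc(O[Si](C(C)C)(C(C)C)C(C)C)c(OC)c2)[C@@H]([C@H](O)c2ccc(O[Si](C(C)C)(C(C)C)C(C)C)c(OC)c2)CO1 | intermediate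
15 | (3R,4R)-4-[(S)-hydroxy(4-hydroxy-3-methoxyphenyl)methyl]-3-[(4-hydroxy-3-methoxyphenyl)methyl]oxolan-2-one | COc1cc(C[C@H]2C(=O)OC[C@@H]2[C@H](O)c2ccc(O)c(OC)c2)ccc1O | target

**Step count**
Total step count: 9
Longest linear sequence: 8 steps (steps 1, 3, 4, 5, 6, 7, 8, 9, from vanillin)

**Steps most likely to fail**

Step 5 (key step). What may go wrong: the enolate formed in situ is protonated or alkylates too slowly beside the bulky dithianyl group, the labile benzylic bromide decomposes before SN2 attack, or some 1,2-addition occurs. Fallback: the two bond formations are decoupled. Setting out from 3 and 6, the conjugate addition is run alone (n-BuLi, THF, −78 °C) and quenched with NH4Cl to give the C3-unsubstituted Michael adduct F1, which is purified. F1 is then deprotonated with LiN(iPr)2 in THF/DMPU at −78 °C and the preformed lithium enolate is benzylated with 5, anti to the C4 dithianyl group. This brings the sequence back to the route at 9.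

Step 6. What may go wrong: cleavage of the aryl silyl ethers by hydroxide, or epimerisation at C4 while the open-chain aldehyde is exposed to base. Fallback: a base-free two-stage sequence from 9. Acid hydrolysis of the menthyl acetal (TFA/H2O, THF, 40 °C) should give the 5-hydroxy lactone F2 (mixture of C5 epimers, in equilibrium with the open aldehyde acid). NaBH4 in EtOH at 0 °C followed by acidification to pH 2 then reduces the open aldehyde form and relactonises, rejoining the route at 12.

Step 8. What may go wrong: poor facial selectivity in hydride delivery, if the catalyst does not differentiate the aryl group from the α-branched ring carbon or if catalyst and substrate preferences are mismatched. Fallback: selectivity is replaced by separation and recycling. From 13, reduction with NaBH4 and CeCl3·7H2O (MeOH/THF, −40 °C) should give 14 together with the (7R)-carbinol epimer F3. The two are separated by chromatography, F3 is oxidised back to 13 with Dess–Martin periodinane and resubmitted, and the route continues from 14.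

**Further compounds**
F1 | step 5 | (4R,5R)-4-{2-[3-methoxy-4-(triisopropylsilyloxy)phenyl]-1,3-dithian-2-yl}-5-(l-menthyloxy)oxolan-2-one | O=C1C[C@@H](C2(SCCCS2)c2ccc(O[Si](C(C)C)(C(C)C)C(C)C)c(OC)c2)[C@H](O[C@@H]2C[C@H](C)CC[C@H]2C(C)C)O1
F2 | step 6 | (3R,4R)-5-hydroxy-3-{[3-methoxy-4-(triisopropylsilyloxy)phenyl]methyl}-4-{2-[3-methoxy-4-(triisopropylsilyloxy)phenyl]-1,3-dithian-2-yl}oxolan-2-one (both C5 epimers) | O=C1[C@H](Cc2ccc(O[Si](C(C)C)(C(C)C)C(C)C)c(OC)c2)[C@@H](C2(SCCCS2)c2ccc(O[Si](C(C)C)(C(C)C)C(C)C)c(OC)c2)C(O)O1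
F3 | step 8 | (3R,4R)-4-{(R)-hydroxy[3-methoxy-4-(triisopropylsilyloxy)phenyl]methyl}-3-{[3-methoxy-4-(triisopropylsilyloxy)phenyl]methyl}oxolan-2-one | O=C1[C@H](Cc2ccc(O[Si](C(C)C)(C(C)C)C(C)C)c(OC)c2)[C@@H]([C@@H](O)c2ccc(O[Si](C(C)C)(C(C)C)C(C)C)c(OC)c2)CO1
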